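## Analysis of the target

Compound 13 is a flavone: a benzene ring A fused to a 4-pyranone ring C, with an aryl ring B on C2. It has no stereocentre. Ring A carries three adjacent oxygens: a free hydroxyl at C5, hydrogen-bonded to the C4 carbonyl, and methyl ethers at C6 and C7; C8 is unsubstituted. Ring B has methyl ethers at C2' and C3' and a free hydroxyl at C5', meta to both C1' and the C3' ether. The sensitive points are the two phenols (the ring B one is electron-rich and oxidisable), the C2=C3 bond, which can be over-reduced, and C2, which hydroxide can attack with ring opening. The difficulty lies in the oxygen pattern, not the skeleton: one of three neighbouring ring A oxygens must be told apart from the other two, the ring B hydroxyl sits where electrophilic substitution does not reliably reach, and ring C must close onto the correct neighbour of C4a. The strategy rests on the fact that C8a, the ring A carbon bearing O1, is ortho to C4a, which carries the C4 acyl carbon, while the C5 oxygen is the other ortho neighbour. In symmetric arene 1 the only C–H lies between bromine and a methoxy group, so one acylation places the future C4 next to a bromine at the future C8a and, through chelation, frees the future C5 oxygen alone.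

## Retrosynthetic reasoning

13 ⇒ 12. The last disconnection cuts the two O–CH2Ph bonds. Both phenols are carried as benzyl ethers because that group survives the amide base of the fragment union and the phosphate and copper conditions of the ring closure. It leaves by neutral hydrogenolysis, so none of the four methyl ethers has to be distinguished from a protecting group. The forward step must cleave two aryl benzyl ethers without saturating the C2=C3 bond.

12 ⇒ 11. Ring C is opened at O1–C8a. A cut at O1–C2 would need a free hydroxyl at C8a that has to be told apart from the C5 oxygen, and a cut at C4–C4a would leave the three ring A oxygens undifferentiated. A bromine at C8a is unambiguous and already sits ortho to the acyl carbon in bromo diketone 11. What is gained is an open-chain 1,3-diketone whose two halves are simple arenes. The forward reaction must arylate the ring B enol oxygen with the aryl bromide under copper catalysis. The C5 oxygen must be capped, because a free hydroxyl there would condense onto the ring B carbonyl and close the pyranone from the other side of ring A.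

11 ⇒ 5 + 10. The diketone is cut between the methylene carbon (future C3) and the ring B carbonyl carbon (future C2), a Claisen disconnection into methyl ketone 5 and ester 10. The cut is placed on this side because the acetyl group of 5 is what a Friedel–Crafts reaction installs on ring A, and because ester 10 cannot enolise, so the condensation has only one direction. The two fragments are of similar size, which makes the route convergent. The forward reaction needs a strong, non-nucleophilic amide base that leaves the aryl bromide alone.

5 ⇒ 4 ⇒ 1 + 2. Removing the benzyl group from 5 gives hydroxy ketone 4. Compound 4 is disconnected at the C4a–C4 aryl–acyl bond and, formally, at one O–CH3 bond, to arene 1 and acid chloride 2. Symmetric 1 has a single kind of C–H, so the acyl group can only enter between the bromine and a methoxy group. The Lewis acid, chelated between the new carbonyl and that methoxy oxygen, then removes its methyl group through 3 and no other. One operation therefore fixes the acyl carbon, the bromine and the one oxygen that must differ from its neighbours.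

10 ⇒ 9 ⇒ 6 + 7. Ester 10 is the benzyl ether of phenol 9, and 9 is disconnected at the C5'–O bond to ester 6. C5' is meta to both the ester and the C3' methoxy group, so electrophiles do not attack there reliably. It is, however, the only C–H of 6 without an ortho substituent, which is the selectivity rule of iridium-catalysed borylation. Diboron 7 therefore delivers boron there (8), and oxidation turns the C–B bond into the C–O bond.

## Alternatives that were turned down

Alternative 1: The C2–C3 bond and the C4–O bond are disconnected together by treating the three-carbon bridge as an isoxazole.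
- Forward: oxime A3 is converted (N-chlorosuccinimide, Et3N) into the ring B nitrile oxide, which adds to terminal alkyne A2 to give the 3,5-diarylisoxazole A1. N–O cleavage (Mo(CO)6 in wet MeCN, or hydrogenation), loss of the ring A benzyl group and acid-induced closure of the freed phenol onto the enaminone would give flavone A4. A4 still needs its C5 methyl ether removed.
- For: the cycloaddition is regiospecific with a terminal alkyne, runs near neutrality and joins the halves without enolate chemistry. On the fragment union it is at least as safe as the Claisen condensation of step 5, and probably safer with two hindered partners.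
- Against: ring C closes through a phenol oxygen, so ring A must arrive with its four oxygens already differentiated. As drawn, the C5 oxygen ends as one of three adjacent methyl ethers, and the final peri-selective demethylation must spare the neighbouring C6 ether. The electron-rich ring B invites ring chlorination during nitrile oxide generation. Alkyne A2 is shielded by two ortho substituents, which leaves time for furoxan dimerisation. Making A2 and A3 adds steps to each half, so the sequence is several steps longer.
- Comparison: the chosen route gives up the mild union. In return a bromine atom defines O1 and chelation singles out the C5 oxygen in the first step, so no ether has to be discriminated at the end.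

Alternative 2: The C4–C4a bond is cut, leading back to the Z-configured aryloxycinnamate A6, the conjugate adduct of symmetric phenol A7 and arylpropiolate A8.
- Forward: P2O5 in MeSO3H turns the ester carbon of A6 into an acylium ion that acylates the phenoxy ring ortho to oxygen and closes ring C with loss of ethanol, giving flavone mesylate A5. Cleavage of the sulfonate leads to A4, and a selective C5 demethylation to 13.
- For: A7 is symmetric, so the Friedel–Crafts closure has no regiochemical choice. Ring A needs neither halogen nor metal, and the step count is comparable. On the simplicity of ring A and of the closure itself it is the stronger plan.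
- Against: only the Z isomer places the acylium near the phenoxy ring. In strong acid the push–pull alkene can isomerise or lose A7 by retro-addition, after which the acylium can attack C6' of ring B (para to the C3' methoxy group) to give an indenone. Hot P2O5/MeSO3H is also harsh for five aryl methyl ethers. The end game needs two discriminations: removal of the mesylate by alkoxide or hydroxide, which also attack C2 of the pyranone, and cleavage of the C5 methyl ether beside the C6 ether.
- Comparison: the chosen strategy accepts a metal-catalysed closure and a brominated ring A. It offers a C5 oxygen fixed as a benzyl ether from the start and a neutral hydrogenolysis at the end.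

Alternative 3: Ring A itself is disconnected, at C5–C4a, back to cyclobutenone A10, a derivative of dimethyl squarate A11 carrying a 6-aryl-4-pyranon-2-yl group on its sp3 carbon.
- Forward: on heating, A10 would open by 4π electrocyclic ring opening to a vinylketene. The ketene carbon closes onto the C5=C6 bond of the pyranone by 6π electrocyclisation, and tautomerisation delivers ring A with the ketene oxygen as the free C5 hydroxyl, A9. A9 is one hydrogenolysis from 13.
- For: the mechanism itself distinguishes the C5 oxygen from the two methoxy groups, with no protecting group on ring A and no regiochemical question. This is more elegant than the chelation-controlled demethylation used here.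
- Against: it constructs a benzene ring that can be bought fully substituted as 1. A10 requires a 2-aryl-4-pyranone functionalised at C6, a cyclobutenone with hydrogen and not hydroxyl on the sp3 carbon (otherwise C8 would carry oxygen), and a cross-coupling to join them. Each is a multi-step task with sensitive intermediates, and the pyranone itself needs diketone chemistry comparable to the whole of the chosen route. The ring opening must also turn the pyranonyl group inward, against the usual torquoselectivity, so the plan depends on reversible opening at high temperature.
- Comparison: the chosen route is far shorter and reaches the same differentiation of the C5 oxygen in its first step.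

Key step: step 6

Remark on the chemistry: diketones 11 and F2 are drawn as diketo tautomers although they should exist largely as chelated enols; F5 and A10 are racemic.

## Route

Step 1
Reactants: 1 5-bromo-1,2,3-trimethoxybenzene; 2 acetyl chloride
Product: 4 1-(6-bromo-2-hydroxy-3,4-dimethoxyphenyl)ethanone, via 1-(6-bromo-2,3,4-trimethoxyphenyl)ethanone 3 (not isolated)
Conditions: AlCl3 (2.5 equiv), CH2Cl2, 0 °C to rt; ice-water work-up
Reagents that add atoms: none
Why: Friedel–Crafts acylation can only take place at the two equivalent C–H positions of 1 (ortho to one outer methoxy group, para to the other), so 3 should form as a single regioisomer; AlCl3 chelated between the new carbonyl and the flanking methoxy oxygen then lets chloride remove that methyl group as chloromethane (chelation-controlled ortho-demethylation), while the two other ethers lack the chelate and should survive at room temperature.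

Step 2
Reactants: 4 1-(6-bromo-2-hydroxy-3,4-dimethoxyphenyl)ethanone
Product: 5 1-[2-(benzyloxy)-6-bromo-3,4-dimethoxyphenyl]ethanone
Conditions: BnBr, K2CO3, DMF, 60 °C
Reagents that add atoms: benzyl bromide, BrCc1ccccc1
Why: Williamson etherification; the hydrogen-bonded, flanked phenol needs warm DMF, but its phenoxide is the only nucleophile present, and the aryl bromide and the ketone are inert to K2CO3.

Step 3
Reactants: 6 methyl 2,3-dimethoxybenzoate; 7 bis(pinacolato)diboron
Product: 9 methyl 5-hydroxy-2,3-dimethoxybenzoate, via methyl 2,3-dimethoxy-5-(pinacolboryl)benzoate 8 (not isolated)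
Conditions: [Ir(OMe)(cod)]2 (1.5 mol%), 4,4'-di-tert-butyl-2,2'-bipyridine (3 mol%), THF, 80 °C; then KHSO5 (as 2KHSO5·KHSO4·K2SO4), acetone–H2O, rt
Reagents that add atoms: potassium peroxymonosulfate, [K+].[O-]S(=O)(=O)OO
Why: Iridium-catalysed C–H borylation is governed by sterics and C5 of 6 is the only C–H without an ortho substituent, so boron should enter meta to both the ester and the C3 methoxy group; peroxymonosulfate then converts C–B into C–O at the same carbon by 1,2-aryl shift (one-pot C–H borylation/oxidation) under near-neutral conditions that spare the methyl ester.

Step 4
Reactants: 9 methyl 5-hydroxy-2,3-dimethoxybenzoate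
Product: 10 methyl 5-(benzyloxy)-2,3-dimethoxybenzoate
Conditions: BnBr, K2CO3, DMF, rt to 50 °C
Reagents that add atoms: benzyl bromide, BrCc1ccccc1
Why: Williamson etherification of an unhindered phenol; anhydrous K2CO3 does not touch the methyl ester.

Step 5
Reactants: 5 1-[2-(benzyloxy)-6-bromo-3,4-dimethoxyphenyl]ethanone; 10 methyl 5-(benzyloxy)-2,3-dimethoxybenzoate
Product: 11 1-[2-(benzyloxy)-6-bromo-3,4-dimethoxyphenyl]-3-[5-(benzyloxy)-2,3-dimethoxyphenyl]propane-1,3-dione
Conditions: LiN(SiMe3)2 (3 equiv), THF, −78 °C to rt; then sat. aq. NH4Cl
Reagents that add atoms: none
Why: Crossed Claisen condensation in which only 5 can enolise and ester 10 has no α-hydrogen; the two ortho substituents shield the carbonyl of 5 from self-aldol addition but leave its enolate carbon free, excess base deprotonates the product diketone and pulls the equilibrium over, and a lithium amide does not exchange with the aryl bromide.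

Step 6
Reactants: 11 1-[2-(benzyloxy)-6-bromo-3,4-dimethoxyphenyl]-3-[5-(benzyloxy)-2,3-dimethoxyphenyl]propane-1,3-dione
Product: 12 5-(benzyloxy)-2-[5-(benzyloxy)-2,3-dimethoxyphenyl]-6,7-dimethoxy-4H-chromen-4-one
Conditions: CuI (10 mol%), 1,10-phenanthroline (20 mol%), K3PO4 (2 equiv), DMF, 100 °C, N2
Reagents that add atoms: none
Why: Intramolecular Ullmann-type C–O coupling, the known copper-catalysed cyclisation of 1-(2-haloaryl)-1,3-diketones to flavones. K3PO4 deprotonates the acidic methylene of 11 and the enolate binds the phenanthroline complex of monovalent copper through oxygen, the ring A carbonyl oxygen placing the metal beside the ortho C–Br bond. Oxidative addition should then give an aryl species of trivalent copper that also carries the ring B enolate oxygen, and C–O reductive elimination from this seven-membered cupracycle forms O1–C8a. Ring C thus closes as a six-membered ring by substitution of an oxygen nucleophile at the aryl carbon, with the leaving bromide outside the new ring (an exo-type closure), and the product gains the stabilised 4-pyranone. No stereocentre is formed. The step needs O- over C-arylation and the right oxygen: attack by the central carbon or by the ring A carbonyl oxygen would give a four-membered ring, so ring size decides both. It also needs the bromide, not a phenol, to define O1; the benzyl ether on the C5 oxygen rules out condensation of that oxygen onto the ring B carbonyl, which would close the pyranone on the wrong side of ring A. The electron-rich ring is a poor partner for uncatalysed substitution, which is why the ligated copper catalyst and the activating ortho acyl group are relied on.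

Step 7
Reactants: 12 5-(benzyloxy)-2-[5-(benzyloxy)-2,3-dimethoxyphenyl]-6,7-dimethoxy-4H-chromen-4-one
Product: 13 5-hydroxy-2-(5-hydroxy-2,3-dimethoxyphenyl)-6,7-dimethoxy-4H-chromen-4-one
Conditions: H2 (1 atm), 10% Pd/C, EtOAc–MeOH, rt
Reagents that add atoms: none
Why: Catalytic hydrogenolysis cleaves both aryl benzyl ethers to the phenols and toluene; the C2=C3 bond of the 4-pyranone is part of a vinylogous ester and is reduced much more slowly, and the methyl ethers are untouched, so stopping at complete debenzylation should give 13.

## Compound list

1 | 5-bromo-1,2,3-trimethoxybenzene | COc1cc(Br)cc(OC)c1OC | starting material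
2 | acetyl chloride | CC(=O)Cl | starting material
3 | 1-(6-bromo-2,3,4-trimethoxyphenyl)ethanone | CC(=O)c1c(Br)cc(OC)c(OC)c1OC | intermediate (not isolated)
4 | 1-(6-bromo-2-hydroxy-3,4-dimethoxyphenyl)ethanone | CC(=O)c1c(Br)cc(OC)c(OC)c1O | intermediate
5 | 1-[2-(benzyloxy)-6-bromo-3,4-dimethoxyphenyl]ethanone | CC(=O)c1c(Br)cc(OC)c(OC)c1OCc2ccccc2 | intermediate
6 | methyl 2,3-dimethoxybenzoate | COC(=O)c1cccc(OC)c1OC | starting material
7 | bis(pinacolato)diboron | CC1(C)OB(OC1(C)C)B1OC(C)(C)C(C)(C)O1 | starting material
8 | methyl 2,3-dimethoxy-5-(4,4,5,5-tetramethyl-1,3,2-dioxaborolan-2-yl)benzoate | COC(=O)c1cc(B2OC(C)(C)C(C)(C)O2)cc(OC)c1OC | intermediate (not isolated)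
9 | methyl 5-hydroxy-2,3-dimethoxybenzoate | COC(=O)c1cc(O)cc(OC)c1OC | intermediate
10 | methyl 5-(benzyloxy)-2,3-dimethoxybenzoate | COC(=O)c1cc(OCc2ccccc2)cc(OC)c1OC | intermediate
11 | 1-[2-(benzyloxy)-6-bromo-3,4-dimethoxyphenyl]-3-[5-(benzyloxy)-2,3-dimethoxyphenyl]propane-1,3-dione | COc1cc(OCc2ccccc2)cc(C(=O)CC(=O)c3c(Br)cc(OC)c(OC)c3OCc4ccccc4)c1OC | intermediate
12 | 5-(benzyloxy)-2-[5-(benzyloxy)-2,3-dimethoxyphenyl]-6,7-dimethoxy-4H-chromen-4-one | COc1cc(OCc2ccccc2)cc(-c3cc(=O)c4c(OCc5ccccc5)c(OC)c(OC)cc4o3)c1OC | intermediate
13 | 5-hydroxy-2-(5-hydroxy-2,3-dimethoxyphenyl)-6,7-dimethoxy-4H-chromen-4-one | COc1cc(O)cc(-c2cc(=O)c3c(O)c(OC)c(OC)cc3o2)c1OC | target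

## Step count and risks

Total step count: 7. Longest linear sequence: 5 steps (steps 1, 2, 5, 6, 7 from 1; equally steps 3, 4, 5, 6, 7 from 6).

Step 6 (key step). The most likely failure is slow oxidative addition into a C–Br bond on an electron-rich ring that is twisted out of the diketonate plane by its two ortho substituents. Protodebromination, or retro-Claisen cleavage of the diketone by phosphate and traces of water at 100 °C, could then overtake the coupling. The fallback sets out from 5 and 10 and comes back at 12, closing O1–C2 instead of O1–C8a. The bromide of 5 is exchanged for hydroxyl by hydroxylation under zerovalent palladium catalysis (Pd2(dba)3, tBuXPhos, KOH, dioxane–H2O, 100 °C) to give 1-[2-(benzyloxy)-6-hydroxy-3,4-dimethoxyphenyl]ethanone F1. Its phenoxide–enolate dianion (LiN(SiMe3)2, 4 equiv, THF) is condensed with ester 10 to give 1-[2-(benzyloxy)-6-hydroxy-3,4-dimethoxyphenyl]-3-[5-(benzyloxy)-2,3-dimethoxyphenyl]propane-1,3-dione F2. Catalytic TsOH in toluene at 80 °C then cyclodehydrates F2 through its only free phenol to 12. Partial loss of the C5 benzyl group at this point would only anticipate step 7.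

Step 5. Conversion may stall because the ester carbonyl of 10 is electron-rich and flanked by a methoxy group, and because the enolate of 5 is quenched by proton transfer from the more acidic product if base runs short. The fallback sets out from 10 and 5 and comes back at 11 by aldol addition and oxidation. LiAlH4 in THF reduces 10 to [5-(benzyloxy)-2,3-dimethoxyphenyl]methanol F3. MnO2 in CH2Cl2 gives 5-(benzyloxy)-2,3-dimethoxybenzaldehyde F4. The lithium enolate of 5 (LiN(SiMe3)2, THF, −78 °C) adds to F4 to give racemic 1-[2-(benzyloxy)-6-bromo-3,4-dimethoxyphenyl]-3-[5-(benzyloxy)-2,3-dimethoxyphenyl]-3-hydroxypropan-1-one F5. Dess–Martin periodinane oxidises F5 to 11.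

Step 1. Excess AlCl3 may go on to cleave the central methoxy group (the future C6 ether), which lies next to the new aluminium phenoxide, and a strong Lewis acid can also cause loss or migration of bromine on so electron-rich a ring. The fallback sets out from 1 and comes back at 4 in two separate operations and makes no new compound (F0). Acylation with acetic anhydride and catalytic CF3SO3H gives 3, which is isolated. BCl3 in CH2Cl2 at −78 to 0 °C then removes only the methyl group that can chelate to the carbonyl.

Step 7. Over-reduction of the C2=C3 bond to the flavanone may set in once the benzyl groups are gone, or the reaction may stop after cleavage of only one ether. The fallback sets out from 12 and comes back at 13 without hydrogen and makes no new compound (F0). BCl3 with pentamethylbenzene as cation scavenger in CH2Cl2 at −78 °C cleaves both aryl benzyl ethers by Lewis acid activation, a temperature at which the methyl ethers should remain intact.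

## Further compounds

F1 | step 6 | 1-[2-(benzyloxy)-6-hydroxy-3,4-dimethoxyphenyl]ethanone | CC(=O)c1c(O)cc(OC)c(OC)c1OCc2ccccc2
F2 | step 6 | 1-[2-(benzyloxy)-6-hydroxy-3,4-dimethoxyphenyl]-3-[5-(benzyloxy)-2,3-dimethoxyphenyl]propane-1,3-dione | COc1cc(OCc2ccccc2)cc(C(=O)CC(=O)c3c(O)cc(OC)c(OC)c3OCc4ccccc4)c1OC
F3 | step 5 | [5-(benzyloxy)-2,3-dimethoxyphenyl]methanol | COc1cc(OCc2ccccc2)cc(CO)c1OC
F4 | step 5 | 5-(benzyloxy)-2,3-dimethoxybenzaldehyde | COc1cc(OCc2ccccc2)cc(C=O)c1OC
F5 | step 5 | 1-[2-(benzyloxy)-6-bromo-3,4-dimethoxyphenyl]-3-[5-(benzyloxy)-2,3-dimethoxyphenyl]-3-hydroxypropan-1-one (racemic) | COc1cc(OCc2ccccc2)cc(C(O)CC(=O)c3c(Br)cc(OC)c(OC)c3OCc4ccccc4)c1OC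
F0 | step 1 | none | none
F0 | step 7 | none | none
A1 | alternative 1 | 3-[5-(benzyloxy)-2,3-dimethoxyphenyl]-5-[2-(benzyloxy)-4,5,6-trimethoxyphenyl]isoxazole | COc1cc(OCc2ccccc2)cc(-c3cc(-c4c(OCc5ccccc5)cc(OC)c(OC)c4OC)on3)c1OC
A2 | alternative 1 | 1-(benzyloxy)-2-ethynyl-3,4,5-trimethoxybenzene | C#Cc1c(OCc2ccccc2)cc(OC)c(OC)c1OC
A3 | alternative 1 | (E)-5-(benzyloxy)-2,3-dimethoxybenzaldehyde oxime | COc1cc(OCc2ccccc2)cc(/C=N/O)c1OC
A4 | alternative 1 | 2-(5-hydroxy-2,3-dimethoxyphenyl)-5,6,7-trimethoxy-4H-chromen-4-one | COc1cc(O)cc(-c2cc(=O)c3c(OC)c(OC)c(OC)cc3o2)c1OC
A5 | alternative 2 | 3,4-dimethoxy-5-(5,6,7-trimethoxy-4-oxo-4H-chromen-2-yl)phenyl methanesulfonate | COc1cc(OS(C)(=O)=O)cc(-c2cc(=O)c3c(OC)c(OC)c(OC)cc3o2)c1OC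
A6 | alternative 2 | ethyl (2Z)-3-{2,3-dimethoxy-5-[(methylsulfonyl)oxy]phenyl}-3-(3,4,5-trimethoxyphenoxy)prop-2-enoate | CCOC(=O)/C=C(\Oc1cc(OC)c(OC)c(OC)c1)c1cc(OS(C)(=O)=O)cc(OC)c1OC
A7 | alternative 2 | 3,4,5-trimethoxyphenol | COc1cc(O)cc(OC)c1OC
A8 | alternative 2 | ethyl 3-{2,3-dimethoxy-5-[(methylsulfonyl)oxy]phenyl}prop-2-ynoate | CCOC(=O)C#Cc1cc(OS(C)(=O)=O)cc(OC)c1OC
A9 | alternative 3 | 2-[5-(benzyloxy)-2,3-dimethoxyphenyl]-5-hydroxy-6,7-dimethoxy-4H-chromen-4-one | COc1cc(OCc4ccccc4)cc(-c2cc(=O)c3c(O)c(OC)c(OC)cc3o2)c1OC
A10 | alternative 3 | 4-{6-[5-(benzyloxy)-2,3-dimethoxyphenyl]-4-oxo-4H-pyran-2-yl}-2,3-dimethoxycyclobut-2-en-1-one (racemic) | COC1=C(OC)C(c2cc(=O)cc(-c3cc(OCc4ccccc4)cc(OC)c3OC)o2)C1=O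
A11 | alternative 3 | dimethyl squarate (3,4-dimethoxycyclobut-3-ene-1,2-dione) | COC1=C(OC)C(=O)C1=O
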